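The route rests on cutting the C11–C12 bond between the ketone carbonyl and the side-chain methine (chain numbered C1–C17 from the ketal ethyl group). The last step, a stereoretentive Pd-catalysed acylation of an enantioenriched secondary alkylcarbastannatrane, joins both halves and installs the C12 stereocentre by transfer from a configurationally stable C–Sn bond. It exploits that C11 is an exocyclic ketone flanked by two epimerisable centres (C10, C12) next to the acid-labile ketal/enol ether of ring A (dihydropyran) and ring B (4H-1,3-dioxin): the neutral, base-free coupling touches neither. Its precursors are bicyclic acid chloride 26 and (R)-stannane 25.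

Key step: step 16

Numbering used below: C3 is the ketal carbon, O7 and O9 are the oxygens on C7 and C9; ring A = O7, C3, C4, C5, C6, C7; ring B = C3, O9, C9, C8, C7, O7.
Assumption: 5-chloro-1-aza-5-stannabicyclo[3.3.3]undecane (23), the trifluoroethyl phosphonate of step 3 and the chiral starting materials 1, 9 and 18 are taken as commercially available.

Step 1
Reactants: 1 methyl (R)-3-hydroxy-2-methylpropanoate
Product: 2 methyl (R)-3-[(tert-butyldimethylsilyl)oxy]-2-methylpropanoate
Conditions: TBSCl, imidazole, DMF, 0 °C to rt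
Reagents that add atoms: tert-butyldimethylsilyl chloride, CC(C)(C)[Si](C)(C)Cl
Why: Silyl ether formation on the primary alcohol masks the hydroxyl for the hydride reduction and leaves the stereocentre untouched.

Step 2
Reactants: 2 methyl (R)-3-[(tert-butyldimethylsilyl)oxy]-2-methylpropanoate
Product: 3 (R)-3-[(tert-butyldimethylsilyl)oxy]-2-methylpropanal
Conditions: iBu2AlH (1.05 equiv), CH2Cl2, −78 °C; aq. KNaC4H4O6
Reagents that add atoms: none
Why: Partial ester reduction at −78 °C should stop at the aluminium hemiacetal and release the α-methyl aldehyde on work-up, which is used at once to avoid racemisation.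

Step 3
Reactants: 3 (R)-3-[(tert-butyldimethylsilyl)oxy]-2-methylpropanal
Product: 4 ethyl (S,Z)-5-[(tert-butyldimethylsilyl)oxy]-2,4-dimethylpent-2-enoate
Conditions: (CF3CH2O)2P(O)CH(CH3)CO2Et, KN(SiMe3)2, 18-crown-6, THF, −78 °C
Reagents that add atoms: ethyl 2-[bis(2,2,2-trifluoroethoxy)phosphoryl]propanoate, CCOC(=O)C(C)P(=O)(OCC(F)(F)F)OCC(F)(F)F
Why: Still–Gennari olefination under dissociating conditions should give the (Z)-trisubstituted enoate by fast elimination from the kinetic adduct, placing the ester carbon (C3) cis to C6 as ring A will require.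

Step 4
Reactants: 4 ethyl (S,Z)-5-[(tert-butyldimethylsilyl)oxy]-2,4-dimethylpent-2-enoate
Product: 6 (S)-3,5-dimethyl-5,6-dihydro-2H-pyran-2-one, via hydroxy ester 5 (not isolated)
Conditions: TsOH·H2O (cat.), MeOH, rt; then PhMe, 60 °C
Reagents that add atoms: none
Why: Acidic desilylation frees the primary alcohol 5, which should lactonise at once onto the cis-disposed ester (acid-catalysed transesterification), so the ring locks the (Z) geometry of C4=C5.

Step 5
Reactants: 6 (S)-3,5-dimethyl-5,6-dihydro-2H-pyran-2-one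
Product: 7 (S,Z)-7-hydroxy-4,6-dimethylhept-4-en-3-one (in equilibrium with its cyclic hemiketal)
Conditions: EtLi (1.1 equiv), Et2O, −78 °C; aq. NH4Cl
Reagents that add atoms: ethyllithium, CC[Li]
Why: 1,2-Addition of one equivalent of the organolithium to the lactone carbonyl should give a lithium lactolate that resists a second addition at −78 °C and opens on work-up to the (Z)-hydroxy enone.

Step 6
Reactants: 7 (S,Z)-7-hydroxy-4,6-dimethylhept-4-en-3-one
Product: 8 (S,Z)-2,4-dimethyl-5-oxohept-3-enal
Conditions: Dess–Martin periodinane, NaHCO3, CH2Cl2, 0 °C; used immediately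
Reagents that add atoms: none
Why: Dess–Martin oxidation of the open-chain primary alcohol under bicarbonate buffering should give the keto aldehyde without epimerising the doubly activated C6 methine.

Step 7
Reactants: 9 (S)-4-benzyl-3-propionyloxazolidin-2-one, 10 propanal
Product: 11 (S)-4-benzyl-3-[(2S,3R)-3-hydroxy-2-methylpentanoyl]oxazolidin-2-one
Conditions: Bu2BOTf, iPr2NEt, CH2Cl2, 0 °C; 10, −78 to 0 °C; H2O2, pH 7 buffer, MeOH
Reagents that add atoms: none
Why: Evans syn aldol reaction, in which the (Z)-boron enolate reacts through a Zimmerman–Traxler transition state on the face opposite the benzyl group and so sets the (2S) methyl centre (the future C10).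

Step 8
Reactants: 11 (S)-4-benzyl-3-[(2S,3R)-3-hydroxy-2-methylpentanoyl]oxazolidin-2-one
Product: 12 (S)-4-benzyl-3-[(S)-2-methyl-3-oxopentanoyl]oxazolidin-2-one
Conditions: SO3·pyridine, DMSO, iPr2NEt, CH2Cl2, −10 °C
Reagents that add atoms: none
Why: Parikh–Doering oxidation of the carbinol should give the β-keto imide without epimerisation, because A(1,3) strain keeps the C10–H bond out of alignment with both carbonyl groups.

Step 9
Reactants: 12 (S)-4-benzyl-3-[(S)-2-methyl-3-oxopentanoyl]oxazolidin-2-one, 8 (S,Z)-2,4-dimethyl-5-oxohept-3-enal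
Product: 13 (S)-4-benzyl-3-[(2S,4R,5S,6S,7Z)-5-hydroxy-2,4,6,8-tetramethyl-3,9-dioxoundec-7-enoyl]oxazolidin-2-one
Conditions: Sn(OTf)2, Et3N, CH2Cl2, −20 °C; then 8, −78 °C
Reagents that add atoms: none
Why: Aldol addition of the (Z)-enolate of divalent tin formed by soft enolisation of the ethyl ketone, in which the C10 methyl centre directs the enolate face to the anti,syn adduct and so sets C7 as (S), a sense that coincides with the anti-Felkin preference of (Z)-enolates for the (S)-α-methyl aldehyde (the C8 centre is erased in step 10).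

Step 10
Reactants: 13 (S)-4-benzyl-3-[(2S,4R,5S,6S,7Z)-5-hydroxy-2,4,6,8-tetramethyl-3,9-dioxoundec-7-enoyl]oxazolidin-2-one
Product: 16 (S)-4-benzyl-3-{(S)-2-[(1S,5S,6S)-1-ethyl-4,6,8-trimethyl-2,9-dioxabicyclo[3.3.1]nona-3,7-dien-3-yl]propanoyl}oxazolidin-2-one, via ring A hemiketal 14 (not isolated), via bridged hemiketal 15 (not isolated)
Conditions: PPTS (cat.), 4 Å MS, PhMe, 50 °C
Reagents that add atoms: none
Why: Acid-catalysed ketalisation cascade in which O7 adds to the C3 ketone (6-exo-trig, 14), the new hemiketal hydroxyl adds to the C9 ketone (6-exo-trig, 15) and water is lost toward C8 to give the ring B enol ether, the C3 configuration being dictated by C7 through the bridged bicycle and loss toward C10 being disfavoured by A(1,3) strain with the imide.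

Step 11
Reactants: 16 (S)-4-benzyl-3-{(S)-2-[(1S,5S,6S)-1-ethyl-4,6,8-trimethyl-2,9-dioxabicyclo[3.3.1]nona-3,7-dien-3-yl]propanoyl}oxazolidin-2-one
Product: 17 (S)-2-[(1S,5S,6S)-1-ethyl-4,6,8-trimethyl-2,9-dioxabicyclo[3.3.1]nona-3,7-dien-3-yl]propanoic acid
Conditions: LiOH, H2O2, THF/H2O, 0 °C; Na2SO3; NaH2PO4 to pH 5; used without storage
Reagents that add atoms: hydrogen peroxide (as LiOOH), OO
Why: Hydroperoxide-mediated imide cleavage at the exocyclic carbonyl should free the acid under conditions too mild to enolise C10, and the base-stable ketal and enol ether meet acid only at pH 5.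

Step 12
Reactants: 18 (S)-pent-4-yn-2-ol
Product: 20 (2S,4E)-5-iodo-4-methylpent-4-en-2-ol, via vinylalane 19 (not isolated)
Conditions: AlMe3 (3 equiv), Cp2ZrCl2 (cat.), CH2Cl2, 0 °C to rt; then I2, THF, −30 °C
Reagents that add atoms: trimethylaluminium, C[Al](C)C; iodine, II
Why: Zr-catalysed carboalumination adds methyl and aluminium syn across the terminal alkyne (methyl to the internal carbon) and iodinolysis with retention should give the (E)-iodoalkene, the carbinol centre coming from 18.

Step 13
Reactants: 20 (2S,4E)-5-iodo-4-methylpent-4-en-2-ol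
Product: 21 (2S,4E)-4-methylhept-4-en-2-ol
Conditions: Et2Zn (2.5 equiv), Pd(dppf)Cl2 (cat.), THF, 50 °C
Reagents that add atoms: diethylzinc, CC[Zn]CC
Why: Negishi cross-coupling with retention of alkene geometry should replace iodine by ethyl, the wide-bite-angle dppf ligand favouring reductive elimination over β-hydride elimination.

Step 14
Reactants: 21 (2S,4E)-4-methylhept-4-en-2-ol
Product: 22 (2S,4E)-4-methylhept-4-en-2-yl methanesulfonate
Conditions: MsCl, Et3N, CH2Cl2, 0 °C
Reagents that add atoms: methanesulfonyl chloride, CS(=O)(=O)Cl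
Why: Sulfonylation on oxygen leaves the configuration at C12 unchanged and provides the leaving group for the displacement.

Step 15
Reactants: 23 5-chloro-1-aza-5-stannabicyclo[3.3.3]undecane, 22 (2S,4E)-4-methylhept-4-en-2-yl methanesulfonate
Product: 25 5-[(2R,4E)-4-methylhept-4-en-2-yl]-1-aza-5-stannabicyclo[3.3.3]undecane, via stannyllithium 24 (not isolated)
Conditions: 23, LiC10H8 (2 equiv), THF, −78 °C; then 22, −78 °C to rt
Reagents that add atoms: none
Why: SN2 displacement of the secondary mesylate by the stannyl anion 24 (from reductive lithiation of chloride 23) should proceed with inversion and give the (R)-configured C12–Sn bond.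

Step 16
Reactants: 17 (S)-2-[(1S,5S,6S)-1-ethyl-4,6,8-trimethyl-2,9-dioxabicyclo[3.3.1]nona-3,7-dien-3-yl]propanoic acid, 25 5-[(2R,4E)-4-methylhept-4-en-2-yl]-1-aza-5-stannabicyclo[3.3.3]undecane
Product: 27 (2S,4R,6E)-2-[(1S,5S,6S)-1-ethyl-4,6,8-trimethyl-2,9-dioxabicyclo[3.3.1]nona-3,7-dien-3-yl]-4,6-dimethylnon-6-en-3-one (CNP0232650.2), via acid chloride 26 (not isolated)
Conditions: Me2C=C(Cl)NMe2 (1.05 equiv), CH2Cl2, 0 °C; then 25, Pd(dba)2 (5 mol %), JackiePhos (10 mol %), PhMe, 60 °C
Reagents that add atoms: none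
Why: Stille-type acyl cross-coupling: the α-chloroenamine converts the acid into acid chloride 26 without liberating HCl, zerovalent palladium inserts into the C–Cl bond, the secondary alkyl group passes from tin to the acyl–palladium chloride (divalent palladium) and reductive elimination forms the C11–C12 bond. The closest known reaction type is the stereoretentive Pd/JackiePhos-catalysed acylation of enantioenriched secondary alkylcarbastannatranes with acyl chlorides. No ring is closed; rings A and B are carried through intact. The only stereocentre delivered in this step, C12, is controlled by the C–Sn configuration of 25, because transmetalation proceeds with retention through a closed SE2 transition state and reductive elimination does not touch that carbon. The step needs selective transfer of the branched alkyl group over the three ring methylenes and over β-hydride elimination, which the transannular N→Sn bond of the stannatrane (it lengthens only the apical Sn–C bond) and the bulky, electron-poor biaryl phosphine should secure. It also needs the C10 and C12 α-centres, the ketal and the enol ether to survive, which the neutral medium free of base and acid should allow.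

Compound list
1 | methyl (R)-3-hydroxy-2-methylpropanoate | COC(=O)[C@H](C)CO | starting material
2 | methyl (R)-3-[(tert-butyldimethylsilyl)oxy]-2-methylpropanoate | COC(=O)[C@H](C)CO[Si](C)(C)C(C)(C)C | intermediate
3 | (R)-3-[(tert-butyldimethylsilyl)oxy]-2-methylpropanal | O=C[C@H](C)CO[Si](C)(C)C(C)(C)C | intermediate
4 | ethyl (S,Z)-5-[(tert-butyldimethylsilyl)oxy]-2,4-dimethylpent-2-enoate | CCOC(=O)/C(C)=C\[C@H](C)CO[Si](C)(C)C(C)(C)C | intermediate
5 | ethyl (S,Z)-5-hydroxy-2,4-dimethylpent-2-enoate | CCOC(=O)/C(C)=C\[C@H](C)CO | intermediate (not isolated)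
6 | (S)-3,5-dimethyl-5,6-dihydro-2H-pyran-2-one | CC1=C[C@H](C)COC1=O | intermediate
7 | (S,Z)-7-hydroxy-4,6-dimethylhept-4-en-3-one | CCC(=O)/C(C)=C\[C@H](C)CO | intermediate
8 | (S,Z)-2,4-dimethyl-5-oxohept-3-enal | CCC(=O)/C(C)=C\[C@H](C)C=O | intermediate
9 | (S)-4-benzyl-3-propionyloxazolidin-2-one | CCC(=O)N1[C@@H](Cc2ccccc2)COC1=O | starting material
10 | propanal | CCC=O | starting material
11 | (S)-4-benzyl-3-[(2S,3R)-3-hydroxy-2-methylpentanoyl]oxazolidin-2-one | CC[C@@H](O)[C@H](C)C(=O)N1[C@@H](Cc2ccccc2)COC1=O | intermediate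
12 | (S)-4-benzyl-3-[(S)-2-methyl-3-oxopentanoyl]oxazolidin-2-one | CCC(=O)[C@H](C)C(=O)N1[C@@H](Cc2ccccc2)COC1=O | intermediate
13 | (S)-4-benzyl-3-[(2S,4R,5S,6S,7Z)-5-hydroxy-2,4,6,8-tetramethyl-3,9-dioxoundec-7-enoyl]oxazolidin-2-one | CCC(=O)/C(C)=C\[C@H](C)[C@H](O)[C@@H](C)C(=O)[C@H](C)C(=O)N1[C@@H](Cc2ccccc2)COC1=O | intermediate
14 | (S)-4-benzyl-3-{(2S,4R)-4-[(2S,3S)-6-ethyl-6-hydroxy-3,5-dimethyl-3,6-dihydro-2H-pyran-2-yl]-2-methyl-3-oxopentanoyl}oxazolidin-2-one (hemiketal epimers) | CCC1(O)O[C@H]([C@@H](C)C(=O)[C@H](C)C(=O)N2[C@@H](Cc3ccccc3)COC2=O)[C@@H](C)C=C1C | intermediate (not isolated)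
15 | (S)-4-benzyl-3-{(S)-2-[(1S,4R,5S,6S)-1-ethyl-3-hydroxy-4,6,8-trimethyl-2,9-dioxabicyclo[3.3.1]non-7-en-3-yl]propanoyl}oxazolidin-2-one (epimers at the hemiketal carbon) | O=C(N3[C@@H](Cc4ccccc4)COC3=O)[C@@H](C)C1(O)[C@H](C)[C@H]2O[C@@](CC)(O1)C(C)=C[C@@H]2C | intermediate (not isolated)
16 | (S)-4-benzyl-3-{(S)-2-[(1S,5S,6S)-1-ethyl-4,6,8-trimethyl-2,9-dioxabicyclo[3.3.1]nona-3,7-dien-3-yl]propanoyl}oxazolidin-2-one | O=C(N3[C@@H](Cc4ccccc4)COC3=O)[C@@H](C)C1=C(C)[C@H]2O[C@@](CC)(O1)C(C)=C[C@@H]2C | intermediate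
17 | (S)-2-[(1S,5S,6S)-1-ethyl-4,6,8-trimethyl-2,9-dioxabicyclo[3.3.1]nona-3,7-dien-3-yl]propanoic acid | OC(=O)[C@@H](C)C1=C(C)[C@H]2O[C@@](CC)(O1)C(C)=C[C@@H]2C | intermediate
18 | (S)-pent-4-yn-2-ol | C#CC[C@H](C)O | starting material
19 | dimethylaluminium (2S,4E)-5-(dimethylalumanyl)-4-methylpent-4-en-2-olate | C[C@H](O[Al](C)C)C/C(C)=C/[Al](C)C | intermediate (not isolated)
20 | (2S,4E)-5-iodo-4-methylpent-4-en-2-ol | C[C@H](O)C/C(C)=C/I | intermediate
21 | (2S,4E)-4-methylhept-4-en-2-ol | CC/C=C(\C)C[C@H](C)O | intermediate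
22 | (2S,4E)-4-methylhept-4-en-2-yl methanesulfonate | CC/C=C(\C)C[C@H](C)OS(C)(=O)=O | intermediate
23 | 5-chloro-1-aza-5-stannabicyclo[3.3.3]undecane | Cl[Sn]12CCCN(CCC1)CCC2 | starting material
24 | 5-lithio-1-aza-5-stannabicyclo[3.3.3]undecane | [Li][Sn]12CCCN(CCC1)CCC2 | intermediate (not isolated)
25 | 5-[(2R,4E)-4-methylhept-4-en-2-yl]-1-aza-5-stannabicyclo[3.3.3]undecane | CC/C=C(\C)C[C@@H](C)[Sn]12CCCN(CCC1)CCC2 | intermediate
26 | (S)-2-[(1S,5S,6S)-1-ethyl-4,6,8-trimethyl-2,9-dioxabicyclo[3.3.1]nona-3,7-dien-3-yl]propanoyl chloride | ClC(=O)[C@@H](C)C1=C(C)[C@H]2O[C@@](CC)(O1)C(C)=C[C@@H]2C | intermediate (not isolated)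
27 | (2S,4R,6E)-2-[(1S,5S,6S)-1-ethyl-4,6,8-trimethyl-2,9-dioxabicyclo[3.3.1]nona-3,7-dien-3-yl]-4,6-dimethylnon-6-en-3-one | CC/C=C(\C)C[C@@H](C)C(=O)[C@@H](C)C1=C(C)[C@H]2O[C@@](CC)(O1)C(C)=C[C@@H]2C | target

Total step count: 16. Longest linear sequence: 10 steps (steps 1–6, 9, 10, 11, 16).

Steps most likely to fail

Step 16. Transfer of the hindered secondary alkyl group to the α-branched acyl–palladium chloride may be too slow, so that decarbonylation, ketene formation from 26 or protodestannylation compete and stereochemical fidelity at C12 is lost. The fallback sets out from alcohol 21 and acid 17 (through acid chloride 26) and comes back at 27. Appel iodination of 21 (I2, PPh3, imidazole, inversion) should give (3E,6R)-6-iodo-4-methylhept-3-ene F1. Iodine–lithium exchange with tBuLi in pentane/Et2O at −100 °C, which retains configuration, should give the secondary alkyllithium F2. Transmetalation with CuBr·P(OEt)3 gives the configurationally stable alkylcopper F3, which is acylated by 26 at −50 °C with retention to give 27.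

Step 10. The cascade may stall at bridged hemiketal 15, or prolonged acid treatment may eliminate water toward C10 or across C7/C8, or trigger retro-aldol cleavage. The fallback sets out from 13 and comes back at 16. Ketalisation of 13 with MeOH, HC(OMe)3 and PPTS should give the bridged mixed methyl ketal F4 (methoxy on C9), which is isolated. Methanol is then removed under kinetic, basic conditions (Me3SiOTf, iPr2NEt, CH2Cl2, −78 to −20 °C, ketal-to-enol-ether conversion); the amine takes the accessible C8–H from the C9 oxocarbenium ion to give 16.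

Step 9. The amine may epimerise or conjugate the doubly activated C6–H of keto aldehyde 8 before addition, or the C3 enone may compete as electrophile, eroding the diastereoselectivity. The fallback sets out from 3, 12 and 10 and comes back at 13; it introduces the ketone only after the aldol. Stork–Zhao-type olefination of 3 with Ph3P=C(CH3)I should give (Z)-iodoalkene silyl ether F5. Acidic desilylation (TsOH, MeOH) gives alcohol F6 and Dess–Martin oxidation gives the non-conjugated aldehyde F7, whose C6–H is far less acidic. The same Sn(OTf)2 aldol with 12 gives iodoalkene adduct F8. Nozaki–Hiyama–Kishi coupling with propanal 10 (CrCl2, NiCl2 cat., DMF) gives allylic alcohol F9 as C3 epimers, and MnO2 oxidises only the allylic carbinol to deliver 13.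

Further compounds
F1 | step 16 | (3E,6R)-6-iodo-4-methylhept-3-ene | CC/C=C(\C)C[C@@H](C)I
F2 | step 16 | [(2R,4E)-4-methylhept-4-en-2-yl]lithium | CC/C=C(\C)C[C@@H](C)[Li]
F3 | step 16 | [(2R,4E)-4-methylhept-4-en-2-yl]copper (triethyl phosphite complex) | CC/C=C(\C)C[C@@H](C)[Cu]
F4 | step 10 | (S)-4-benzyl-3-{(S)-2-[(1S,4R,5S,6S)-1-ethyl-3-methoxy-4,6,8-trimethyl-2,9-dioxabicyclo[3.3.1]non-7-en-3-yl]propanoyl}oxazolidin-2-one (epimers at the methoxy carbon) | O=C(N3[C@@H](Cc4ccccc4)COC3=O)[C@@H](C)C1(OC)[C@H](C)[C@H]2O[C@@](CC)(O1)C(C)=C[C@@H]2C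
F5 | step 9 | tert-butyl{[(2S,3Z)-4-iodo-2-methylpent-3-en-1-yl]oxy}dimethylsilane | I/C(C)=C\[C@H](C)CO[Si](C)(C)C(C)(C)C
F6 | step 9 | (2S,3Z)-4-iodo-2-methylpent-3-en-1-ol | I/C(C)=C\[C@H](C)CO
F7 | step 9 | (2S,3Z)-4-iodo-2-methylpent-3-enal | I/C(C)=C\[C@H](C)C=O
F8 | step 9 | (S)-4-benzyl-3-[(2S,4R,5S,6S,7Z)-5-hydroxy-8-iodo-2,4,6-trimethyl-3-oxonon-7-enoyl]oxazolidin-2-one | I/C(C)=C\[C@H](C)[C@H](O)[C@@H](C)C(=O)[C@H](C)C(=O)N1[C@@H](Cc2ccccc2)COC1=O
F9 | step 9 | (S)-4-benzyl-3-[(2S,4R,5S,6S,7Z)-5,9-dihydroxy-2,4,6,8-tetramethyl-3-oxoundec-7-enoyl]oxazolidin-2-one (C9 epimers) | CCC(O)/C(C)=C\[C@H](C)[C@H](O)[C@@H](C)C(=O)[C@H](C)C(=O)N1[C@@H](Cc2ccccc2)COC1=O
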